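**Retrosynthetic overview**

1. Feature: in ring A (the benzo ring) of the 2,3-dihydrobenzofuran, C7a carries the ring oxygen O1 and the adjacent C7 carries OMe. Both C–O bonds are traced back to one C7a≡C7 aryne.
2. Key disconnection: O1–C7a and C7–B (later C7–O) form in one operation. A tethered C2 alkoxide adds to the aryne and closes the dihydrofuran ring, the only ring built in the route, and the resulting C7 aryllithium is borylated. The aryne comes from a 2-fluoroaryl group.
3. The acyclic (1R,2R) fluoroaryl alcohol comes from a racemic α-aryl ketone by dynamic kinetic asymmetric transfer hydrogenation. The ketone comes from Pd-catalysed α-arylation (C3–C3a bond) of a MOM-protected syringyl ethyl ketone with acetal-protected 3-bromo-4-fluorobenzaldehyde.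
4. End game: C7–B → C7–OH → C7–OMe; C5 acetal → aldehyde → E-propenyl (Julia–Kocienski); MOM removal. Rings A and B are bought as arenes.

Key step: step 7

Remark: 5-(ethylsulfonyl)-1-phenyl-1H-tetrazole is taken as a purchasable reagent, and the sense of induction in step 6 is assigned from the usual behaviour of aryl ketones with RuCl[(R,R)-TsDPEN](p-cymene).

**Route**

Step 1
Reactants: 1 3-bromo-4-fluorobenzaldehyde
Product: 2 2-(3-bromo-4-fluorophenyl)-1,3-dioxolane
Conditions: HOCH2CH2OH, p-TsOH·H2O (cat.), toluene, reflux, Dean–Stark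
Reagents that add atoms: ethylene glycol, OCCO
Why: Acid-catalysed acetalisation with azeotropic removal of water masks the aldehyde as a dioxolane that tolerates the enolate, hydride and lithium amide steps that follow.

Step 2
Reactants: 3 syringaldehyde
Product: 4 3,5-dimethoxy-4-(methoxymethoxy)benzaldehyde
Conditions: MOMCl, i-Pr2NEt, CH2Cl2, 0 °C → rt
Reagents that add atoms: chloromethyl methyl ether, COCCl
Why: Williamson-type O-alkylation of the acidic syringyl phenol gives a MOM ether that is inert to NaOt-Bu, lithium amide, peroxide and methylation conditions and can be removed at the end without hydrogenolysis.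

Step 3
Reactants: 4 3,5-dimethoxy-4-(methoxymethoxy)benzaldehyde
Product: 5 rac-1-[3,5-dimethoxy-4-(methoxymethoxy)phenyl]propan-1-ol
Conditions: EtMgBr, THF, 0 °C → rt; aq. work-up
Reagents that add atoms: ethylmagnesium bromide, CC[Mg]Br
Why: Grignard addition to the aryl aldehyde installs the two carbons that become C3 and its methyl group, and the racemic carbinol centre is erased in step 4.

Step 4
Reactants: 5 rac-1-[3,5-dimethoxy-4-(methoxymethoxy)phenyl]propan-1-ol
Product: 6 1-[3,5-dimethoxy-4-(methoxymethoxy)phenyl]propan-1-one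
Conditions: MnO2 (activated, excess), CH2Cl2, rt
Reagents that add atoms: none
Why: MnO2 oxidation of the electron-rich benzylic alcohol gives the aryl ethyl ketone without affecting the MOM acetal.

Step 5
Reactants: 6 1-[3,5-dimethoxy-4-(methoxymethoxy)phenyl]propan-1-one; 2 2-(3-bromo-4-fluorophenyl)-1,3-dioxolane
Product: 7 rac-2-[5-(1,3-dioxolan-2-yl)-2-fluorophenyl]-1-[3,5-dimethoxy-4-(methoxymethoxy)phenyl]propan-1-one
Conditions: Pd(OAc)2 (cat.), Xantphos, NaOt-Bu, toluene, 80 °C
Reagents that add atoms: none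
Why: Palladium-catalysed ketone α-arylation (Buchwald–Hartwig type), in which zerovalent palladium inserts into C–Br and not C–F, the sodium enolate of 6 transmetalates and reductive elimination forms the future C3–C3a bond, while a second arylation is blocked at the now tertiary α-carbon and the α-centre is left racemic and labile by design.

Step 6
Reactants: 7 rac-2-[5-(1,3-dioxolan-2-yl)-2-fluorophenyl]-1-[3,5-dimethoxy-4-(methoxymethoxy)phenyl]propan-1-one
Product: 8 (1R,2R)-2-[5-(1,3-dioxolan-2-yl)-2-fluorophenyl]-1-[3,5-dimethoxy-4-(methoxymethoxy)phenyl]propan-1-ol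
Conditions: RuCl[(R,R)-TsDPEN](p-cymene) (cat.), HCO2H/DBU (DBU in slight excess), DMF, 40 °C
Reagents that add atoms: none
Why: Noyori asymmetric transfer hydrogenation under dynamic kinetic resolution, in which DBU enolises the α-aryl ketone so that its enantiomers interconvert, the (R,R)-ligated ruthenium hydride holds the ketone aryl group in its arene CH/π pocket and sets C1 as R, and it should reduce fastest the (2R)-ketone, for which that face is also the Felkin–Anh face (hydride anti to the α-aryl group), so that C2 is set by the resolution and the like (1R,2R) isomer results.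

Step 7
Reactants: 8 (1R,2R)-2-[5-(1,3-dioxolan-2-yl)-2-fluorophenyl]-1-[3,5-dimethoxy-4-(methoxymethoxy)phenyl]propan-1-ol; 9 trimethyl borate
Product: 14 [(2R,3R)-5-(1,3-dioxolan-2-yl)-2-[3,5-dimethoxy-4-(methoxymethoxy)phenyl]-3-methyl-2,3-dihydro-1-benzofuran-7-yl]boronic acid, via ortho-lithiated fluoroarene alkoxide 10 (not isolated), via aryne alkoxide 11 (not isolated), via C7 aryllithium 12 (not isolated), via lithium aryltrimethoxyborate 13 (not isolated)
Conditions: lithium 2,2,6,6-tetramethylpiperidide (3 equiv), THF, −78 → −25 °C; recool to −78 °C, B(OMe)3 (excess), → rt; aq. work-up (pH 7)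
Reagents that add atoms: trimethyl borate, COB(OC)OC; water, O
Why: The first equivalent of lithium amide forms the lithium alkoxide and a second removes H-3′ of the fluoroarene, the only hydrogen ortho to fluorine, to give 10, which loses LiF on warming to the C2′–C3′ aryne 11 (future C7a–C7). The alkoxide oxygen, three atoms away, adds to the nearer aryne carbon in a 5-exo-dig closure of the dihydrofuran ring (O1–C7a bond) and leaves the carbanion on C7 as aryllithium 12, since attack at the far carbon would need a meta-bridged ring. Trimethyl borate then forms the C7–B bond as ate complex 13, which is hydrolysed to boronic acid 14 on work-up. The closest known reaction type is the aryne cyclisation of tethered alkoxide or amide nucleophiles with electrophilic capture of the ortho-aryllithium so formed. No stereocentre is formed or touched, so the (1R,2R) diad of 8 should pass unchanged into the trans (2R,3R) ring. The step needs regiocontrol of metalation and of addition across the aryne: the first is secured by the single hydrogen ortho to fluorine and by a base too weak to metalate the anisole-type positions irreversibly, the second by the tether on the carbon next to the aryne.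

Step 8
Reactants: 14 [(2R,3R)-5-(1,3-dioxolan-2-yl)-2-[3,5-dimethoxy-4-(methoxymethoxy)phenyl]-3-methyl-2,3-dihydro-1-benzofuran-7-yl]boronic acid
Product: 15 (2R,3R)-5-(1,3-dioxolan-2-yl)-2-[3,5-dimethoxy-4-(methoxymethoxy)phenyl]-3-methyl-2,3-dihydro-1-benzofuran-7-ol
Conditions: 30% H2O2, aq. NaOH, THF, 0 °C → rt
Reagents that add atoms: hydrogen peroxide, OO
Why: Boronic acid oxidation, in which hydroperoxide adds to boron and the aryl group migrates from boron to oxygen at C7, under basic conditions that leave the dioxolane and MOM ether intact.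

Step 9
Reactants: 15 (2R,3R)-5-(1,3-dioxolan-2-yl)-2-[3,5-dimethoxy-4-(methoxymethoxy)phenyl]-3-methyl-2,3-dihydro-1-benzofuran-7-ol
Product: 16 2-[(2R,3R)-2-[3,5-dimethoxy-4-(methoxymethoxy)phenyl]-7-methoxy-3-methyl-2,3-dihydro-1-benzofuran-5-yl]-1,3-dioxolane
Conditions: MeI, K2CO3, DMF, rt
Reagents that add atoms: iodomethane, CI
Why: Williamson methylation of the only free phenol gives the C7 methoxy group, the ring B phenol being still protected.

Step 10
Reactants: 16 2-[(2R,3R)-2-[3,5-dimethoxy-4-(methoxymethoxy)phenyl]-7-methoxy-3-methyl-2,3-dihydro-1-benzofuran-5-yl]-1,3-dioxolane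
Product: 17 (2R,3R)-2-[3,5-dimethoxy-4-(methoxymethoxy)phenyl]-7-methoxy-3-methyl-2,3-dihydro-1-benzofuran-5-carbaldehyde
Conditions: PPTS (cat.), acetone/H2O, 40 °C
Reagents that add atoms: water, O
Why: Mild acid-catalysed acetal hydrolysis should cleave the aryl dioxolane, whose oxocarbenium ion is stabilised by the para ring oxygen O1, much faster than the phenolic MOM ether.

Step 11
Reactants: 17 (2R,3R)-2-[3,5-dimethoxy-4-(methoxymethoxy)phenyl]-7-methoxy-3-methyl-2,3-dihydro-1-benzofuran-5-carbaldehyde; 18 5-(ethylsulfonyl)-1-phenyl-1H-tetrazole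
Product: 19 (2R,3R)-2-[3,5-dimethoxy-4-(methoxymethoxy)phenyl]-7-methoxy-3-methyl-5-[(E)-prop-1-enyl]-2,3-dihydro-1-benzofuran
Conditions: KN(SiMe3)2, DME, −60 °C → rt
Reagents that add atoms: 5-(ethylsulfonyl)-1-phenyl-1H-tetrazole, CCS(=O)(=O)c1nnnn1-c1ccccc1
Why: Julia–Kocienski olefination, in which the metalated phenyltetrazolyl sulfone adds to the aldehyde and Smiles rearrangement with loss of SO2 and tetrazololate follows, should give the E-propenyl group from an aryl aldehyde under these conditions.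

Step 12
Reactants: 19 (2R,3R)-2-[3,5-dimethoxy-4-(methoxymethoxy)phenyl]-7-methoxy-3-methyl-5-[(E)-prop-1-enyl]-2,3-dihydro-1-benzofuran
Product: 20 2,6-dimethoxy-4-[(2R,3R)-7-methoxy-3-methyl-5-[(E)-prop-1-enyl]-2,3-dihydro-1-benzofuran-2-yl]phenol
Conditions: conc. HCl (cat.), MeOH, rt
Reagents that add atoms: none
Why: Acid-catalysed acetal exchange with methanol removes the MOM group as dimethoxymethane under conditions mild enough that the E-propenyl group and the trans ring should survive, and neither stereocentre is involved.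

**Compound list**

1 | 3-bromo-4-fluorobenzaldehyde | O=Cc1ccc(F)c(Br)c1 | starting material
2 | 2-(3-bromo-4-fluorophenyl)-1,3-dioxolane | O1CCOC1c1ccc(F)c(Br)c1 | intermediate
3 | syringaldehyde (4-hydroxy-3,5-dimethoxybenzaldehyde) | COc1cc(C=O)cc(OC)c1O | starting material
4 | 3,5-dimethoxy-4-(methoxymethoxy)benzaldehyde | COCOc1c(OC)cc(C=O)cc1OC | intermediate
5 | rac-1-[3,5-dimethoxy-4-(methoxymethoxy)phenyl]propan-1-ol | CCC(O)c1cc(OC)c(OCOC)c(OC)c1 | intermediate
6 | 1-[3,5-dimethoxy-4-(methoxymethoxy)phenyl]propan-1-one | CCC(=O)c1cc(OC)c(OCOC)c(OC)c1 | intermediate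
7 | rac-2-[5-(1,3-dioxolan-2-yl)-2-fluorophenyl]-1-[3,5-dimethoxy-4-(methoxymethoxy)phenyl]propan-1-one | O1CCOC1c1ccc(F)c(c1)C(C)C(=O)c1cc(OC)c(OCOC)c(OC)c1 | intermediate
8 | (1R,2R)-2-[5-(1,3-dioxolan-2-yl)-2-fluorophenyl]-1-[3,5-dimethoxy-4-(methoxymethoxy)phenyl]propan-1-ol | O1CCOC1c1ccc(F)c(c1)[C@@H](C)[C@H](c1cc(OC)c(OCOC)c(OC)c1)O | intermediate
9 | trimethyl borate | COB(OC)OC | starting material
10 | lithium (1R,2R)-2-[5-(1,3-dioxolan-2-yl)-2-fluoro-3-lithiophenyl]-1-[3,5-dimethoxy-4-(methoxymethoxy)phenyl]propan-1-olate | O1CCOC1c1cc([Li])c(F)c(c1)[C@@H](C)[C@H](c1cc(OC)c(OCOC)c(OC)c1)O[Li] | intermediate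
11 | lithium (1R,2R)-2-[5-(1,3-dioxolan-2-yl)-2,3-didehydrophenyl]-1-[3,5-dimethoxy-4-(methoxymethoxy)phenyl]propan-1-olate (aryne) | O1CCOC1C1=CC#CC(=C1)[C@@H](C)[C@H](c1cc(OC)c(OCOC)c(OC)c1)O[Li] | intermediate
12 | [(2R,3R)-5-(1,3-dioxolan-2-yl)-2-[3,5-dimethoxy-4-(methoxymethoxy)phenyl]-3-methyl-2,3-dihydro-1-benzofuran-7-yl]lithium | O1CCOC1c1cc([Li])c2c(c1)[C@@H](C)[C@H](c1cc(OC)c(OCOC)c(OC)c1)O2 | intermediate
13 | lithium [(2R,3R)-5-(1,3-dioxolan-2-yl)-2-[3,5-dimethoxy-4-(methoxymethoxy)phenyl]-3-methyl-2,3-dihydro-1-benzofuran-7-yl]trimethoxyborate | O1CCOC1c1cc([B-](OC)(OC)OC)c2c(c1)[C@@H](C)[C@H](c1cc(OC)c(OCOC)c(OC)c1)O2.[Li+] | intermediate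
14 | [(2R,3R)-5-(1,3-dioxolan-2-yl)-2-[3,5-dimethoxy-4-(methoxymethoxy)phenyl]-3-methyl-2,3-dihydro-1-benzofuran-7-yl]boronic acid | O1CCOC1c1cc(B(O)O)c2c(c1)[C@@H](C)[C@H](c1cc(OC)c(OCOC)c(OC)c1)O2 | intermediate
15 | (2R,3R)-5-(1,3-dioxolan-2-yl)-2-[3,5-dimethoxy-4-(methoxymethoxy)phenyl]-3-methyl-2,3-dihydro-1-benzofuran-7-ol | O1CCOC1c1cc(O)c2c(c1)[C@@H](C)[C@H](c1cc(OC)c(OCOC)c(OC)c1)O2 | intermediate
16 | 2-[(2R,3R)-2-[3,5-dimethoxy-4-(methoxymethoxy)phenyl]-7-methoxy-3-methyl-2,3-dihydro-1-benzofuran-5-yl]-1,3-dioxolane | O1CCOC1c1cc(OC)c2c(c1)[C@@H](C)[C@H](c1cc(OC)c(OCOC)c(OC)c1)O2 | intermediate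
17 | (2R,3R)-2-[3,5-dimethoxy-4-(methoxymethoxy)phenyl]-7-methoxy-3-methyl-2,3-dihydro-1-benzofuran-5-carbaldehyde | O=Cc1cc(OC)c2c(c1)[C@@H](C)[C@H](c1cc(OC)c(OCOC)c(OC)c1)O2 | intermediate
18 | 5-(ethylsulfonyl)-1-phenyl-1H-tetrazole | CCS(=O)(=O)c1nnnn1-c1ccccc1 | starting material
19 | (2R,3R)-2-[3,5-dimethoxy-4-(methoxymethoxy)phenyl]-7-methoxy-3-methyl-5-[(E)-prop-1-enyl]-2,3-dihydro-1-benzofuran | C/C=C/c1cc(OC)c2c(c1)[C@@H](C)[C@H](c1cc(OC)c(OCOC)c(OC)c1)O2 | intermediate
20 | 2,6-dimethoxy-4-[(2R,3R)-7-methoxy-3-methyl-5-[(E)-prop-1-enyl]-2,3-dihydro-1-benzofuran-2-yl]phenol | C/C=C/c1cc(OC)c2c(c1)[C@@H](C)[C@H](c1cc(OC)c(O)c(OC)c1)O2 | target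

**Step count**

Total: 12 steps. Longest linear sequence: 11 steps (steps 2–12, from syringaldehyde).

**Steps most likely to fail**

Step 7. The C7 carbanion may be protonated by the liberated 2,2,6,6-tetramethylpiperidine before the borate is added, or the aryne may be consumed intermolecularly; either would give material without the C7 substituent. The fallback closes the ring without an aryne and oxygenates C7 afterwards. It sets out from 8: KOt-Bu in DMF at 90 °C should displace fluoride by intramolecular SNAr to give the C7-unsubstituted dihydrobenzofuran, 2-[(2R,3R)-2-[3,5-dimethoxy-4-(methoxymethoxy)phenyl]-3-methyl-2,3-dihydro-1-benzofuran-5-yl]-1,3-dioxolane F1. Iridium-catalysed C–H borylation ([Ir(OMe)(cod)]2, 4,4′-di-tert-butyl-2,2′-bipyridine, B2pin2, THF, 80 °C) should then functionalise C7–H. C4 lies between two carbon substituents, C6 is next to the branched dioxolanyl group, both ring B hydrogens sit between OMe and the benzylic carbon, and a ring-fused ether oxygen is tolerated ortho to the new C–B bond. This should give the pinacol boronate, 2-[(2R,3R)-5-(1,3-dioxolan-2-yl)-2-[3,5-dimethoxy-4-(methoxymethoxy)phenyl]-3-methyl-2,3-dihydro-1-benzofuran-7-yl]-4,4,5,5-tetramethyl-1,3,2-dioxaborolane F2. Oxidation with H2O2/NaOH comes back to the route at phenol 15.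

Step 6. Enolisation of 7 may be slower than reduction, or catalyst and substrate preferences may not reinforce each other, so that the resolution is incomplete and diastereo- and enantioselectivity fall short. The fallback replaces catalyst control by substrate control plus resolution. It sets out from 7: LiBH(s-Bu)3 in THF at −78 °C should give, by Felkin–Anh addition, the racemic like alcohol, rac-(1R,2R)-2-[5-(1,3-dioxolan-2-yl)-2-fluorophenyl]-1-[3,5-dimethoxy-4-(methoxymethoxy)phenyl]propan-1-ol F3. Esterification with (S)-2-methoxy-2-phenylacetic acid (DCC, DMAP, CH2Cl2) gives two diastereomeric esters, and chromatography separates the wanted (1R,2R)-2-[5-(1,3-dioxolan-2-yl)-2-fluorophenyl]-1-[3,5-dimethoxy-4-(methoxymethoxy)phenyl]propyl (2S)-2-methoxy-2-phenylacetate F4 from its (1S,2S)-configured diastereomer, (1S,2S)-2-[5-(1,3-dioxolan-2-yl)-2-fluorophenyl]-1-[3,5-dimethoxy-4-(methoxymethoxy)phenyl]propyl (2S)-2-methoxy-2-phenylacetate F5. Saponification of F4 (LiOH, THF/MeOH/H2O) comes back to the route at 8.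

Step 12. Acid may add methanol to, or oligomerise, the electron-rich propenyl arene, or ionise the benzylic C2–O1 bond, before the MOM ether is fully cleaved. The fallback removes all acid-labile groups before the alkene exists. It sets out from 16: aqueous HCl in THF at 40 °C should cleave dioxolane and MOM ether together to give the hydroxy aldehyde, (2R,3R)-2-(4-hydroxy-3,5-dimethoxyphenyl)-7-methoxy-3-methyl-2,3-dihydro-1-benzofuran-5-carbaldehyde F6. Julia–Kocienski olefination of its potassium phenoxide (18, excess KN(SiMe3)2, DME, −60 °C → rt) comes back to the route at target 20.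

**Further compounds**

F1 | step 7 | 2-[(2R,3R)-2-[3,5-dimethoxy-4-(methoxymethoxy)phenyl]-3-methyl-2,3-dihydro-1-benzofuran-5-yl]-1,3-dioxolane | O1CCOC1c1ccc2c(c1)[C@@H](C)[C@H](c1cc(OC)c(OCOC)c(OC)c1)O2
F2 | step 7 | 2-[(2R,3R)-5-(1,3-dioxolan-2-yl)-2-[3,5-dimethoxy-4-(methoxymethoxy)phenyl]-3-methyl-2,3-dihydro-1-benzofuran-7-yl]-4,4,5,5-tetramethyl-1,3,2-dioxaborolane | O1CCOC1c1cc(B3OC(C)(C)C(C)(C)O3)c2c(c1)[C@@H](C)[C@H](c1cc(OC)c(OCOC)c(OC)c1)O2
F3 | step 6 | rac-(1R,2R)-2-[5-(1,3-dioxolan-2-yl)-2-fluorophenyl]-1-[3,5-dimethoxy-4-(methoxymethoxy)phenyl]propan-1-ol (racemate, one enantiomer drawn) | O1CCOC1c1ccc(F)c(c1)[C@@H](C)[C@H](c1cc(OC)c(OCOC)c(OC)c1)O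
F4 | step 6 | (1R,2R)-2-[5-(1,3-dioxolan-2-yl)-2-fluorophenyl]-1-[3,5-dimethoxy-4-(methoxymethoxy)phenyl]propyl (2S)-2-methoxy-2-phenylacetate | O1CCOC1c1ccc(F)c(c1)[C@@H](C)[C@H](c1cc(OC)c(OCOC)c(OC)c1)OC(=O)[C@@H](OC)c1ccccc1
F5 | step 6 | (1S,2S)-2-[5-(1,3-dioxolan-2-yl)-2-fluorophenyl]-1-[3,5-dimethoxy-4-(methoxymethoxy)phenyl]propyl (2S)-2-methoxy-2-phenylacetate | O1CCOC1c1ccc(F)c(c1)[C@H](C)[C@@H](c1cc(OC)c(OCOC)c(OC)c1)OC(=O)[C@@H](OC)c1ccccc1
F6 | step 12 | (2R,3R)-2-(4-hydroxy-3,5-dimethoxyphenyl)-7-methoxy-3-methyl-2,3-dihydro-1-benzofuran-5-carbaldehyde | O=Cc1cc(OC)c2c(c1)[C@@H](C)[C@H](c1cc(OC)c(O)c(OC)c1)O2
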